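**Plan**

- Numbering: C1 = angular-methyl carbon, C2/C3 = CH2, C4 = isopropyl carbinol carbon, C5 = ring-fusion CH; C6 (aroyloxy)–C7–C8 (methyl)=C9–C10 (tigloyloxy) complete the seven-membered ring. β = face of the C1 methyl, α = the other face.
- Enabling feature: C6 and C10 are the two seven-ring atoms bonded to the C1–C5 edge of the cyclopentane, and they are joined to each other only through C7–C8–C9. The hydroazulene is therefore a cyclopentane-fused cyclobutanone [C6(=O)–C10 on C1–C5] with that three-carbon unit inserted into its C6–C10 bond.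
- Retrosynthesis: (a) both ester C–O bonds; (b) C10–OH/C8=C9 back to a 9α,10α-epoxy dienone, and this to a C6 ketone with leaving groups on C8 and C10; (c) C6–C7 cut with C6–C10 re-formed (radical ring expansion); (d) C9–C10 (radical allylation); (e) C1–C10 and C5–C6 (dichloroketene [2+2]); (f) cyclopentene from (R)-terpinen-4-ol by loss of one ring carbon.
- Forward: five-membered ring (ozonolysis, aldol condensation, decarbonylation) → four-membered ring ([2+2]) → side chain on C10 → seven-membered ring by three-carbon ring expansion → dienone, epoxide, reductive opening, two acylations.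
- Stereochemistry: C4 from terpinen-4-ol; C1 from ketene addition anti to the isopropyl group; C5 inverted by kinetic protonation of the C5 enolate; C10 from epoxidation anti to the angular methyl; C6 from a thermodynamically controlled ketone reduction.

Key step: step 8

Remark: commercial (R)-(−)-terpinen-4-ol is taken as enantiomerically pure (enriched beforehand if necessary); C8 in 13–14 and C10 in 14–15 are left as epimer mixtures because both carbons become sp2 in step 9.

**Route**

Step 1
Reactants: 1 (R)-(−)-terpinen-4-ol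
Product: 2 (R)-triethyl{[4-methyl-1-(propan-2-yl)cyclohex-3-en-1-yl]oxy}silane
Conditions: Et3SiOTf, 2,6-lutidine, CH2Cl2, 0 °C → rt
Reagents that add atoms: triethylsilyl trifluoromethanesulfonate, CC[Si](CC)(CC)OS(=O)(=O)C(F)(F)F
Why: Silyl ether formation with the silyl triflate protects the tertiary alcohol for the ozonolysis and the later enolate and radical steps without touching the stereocentre.

Step 2
Reactants: 2 (R)-triethyl{[4-methyl-1-(propan-2-yl)cyclohex-3-en-1-yl]oxy}silane
Product: 4 (R)-6-oxo-3-(propan-2-yl)-3-[(triethylsilyl)oxy]heptanal, via ozonide 3 (not isolated)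
Conditions: O3, CH2Cl2, −78 °C; then PPh3, −78 °C → rt
Reagents that add atoms: ozone, [O-][O+]=O
Why: Ozonolysis with reductive work-up cleaves the only C=C bond to the keto aldehyde and leaves the quaternary carbinol carbon unchanged.

Step 3
Reactants: 4 (R)-6-oxo-3-(propan-2-yl)-3-[(triethylsilyl)oxy]heptanal
Product: 6 (S)-2-methyl-5-(propan-2-yl)-5-[(triethylsilyl)oxy]cyclopent-1-ene-1-carbaldehyde, via aldol adduct 5 (not isolated)
Conditions: piperidine (cat.), AcOH (cat.), benzene, 4 Å MS, 80 °C
Reagents that add atoms: none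
Why: Amine-catalysed intramolecular aldol condensation, in which the aldehyde-derived enamine attacks the methyl ketone and dehydration gives the conjugated cyclopentenecarbaldehyde, the usual outcome for 6-oxoheptanals under piperidinium acetate catalysis.

Step 4
Reactants: 6 (S)-2-methyl-5-(propan-2-yl)-5-[(triethylsilyl)oxy]cyclopent-1-ene-1-carbaldehyde
Product: 7 (S)-triethyl{[3-methyl-1-(propan-2-yl)cyclopent-2-en-1-yl]oxy}silane
Conditions: RhCl(PPh3)3 (1.1 equiv), PhCN, 150 °C
Reagents that add atoms: none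
Why: Tsuji–Wilkinson decarbonylation (insertion into the formyl C–H bond, CO extrusion, reductive elimination) replaces CHO by H at the same alkene carbon and gives the trisubstituted cyclopentene.

Step 5
Reactants: 7 (S)-triethyl{[3-methyl-1-(propan-2-yl)cyclopent-2-en-1-yl]oxy}silane; 8 trichloroacetyl chloride
Product: 10 (1S,4S,5S)-7,7-dichloro-1-methyl-4-(propan-2-yl)-4-[(triethylsilyl)oxy]bicyclo[3.2.0]heptan-6-one, via dichloroketene 9 (not isolated)
Conditions: zinc–copper couple, Et2O/DME, 0 °C → rt, slow addition of 8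
Reagents that add atoms: none
Why: Ketene–alkene [2+2] cycloaddition of dichloroketene (from zinc dechlorination of 8) tolerates hindered trisubstituted alkenes, joins the carbonyl carbon to the less substituted alkene carbon C5 and CCl2 to C1, and should occur suprafacially on the face anti to the isopropyl group (syn to the slimmer silyloxy group), which sets C1 and the cis fusion at C5.

Step 6
Reactants: 10 (1S,4S,5S)-7,7-dichloro-1-methyl-4-(propan-2-yl)-4-[(triethylsilyl)oxy]bicyclo[3.2.0]heptan-6-one; 11 tributyl(2-methylprop-2-en-1-yl)stannane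
Product: 12 (1S,4S,5S,7S)-7-chloro-1-methyl-7-(2-methylprop-2-en-1-yl)-4-(propan-2-yl)-4-[(triethylsilyl)oxy]bicyclo[3.2.0]heptan-6-one (allyl group exo)
Conditions: AIBN (cat.), benzene, 80 °C
Reagents that add atoms: none
Why: Keck radical allylation, in which Bu3Sn• abstracts one activated chlorine and the α-keto radical adds to the stannane from the exo (convex) face, so the C9 chain ends up exo as the ring expansion requires, while the hindered tertiary monochloride should react too slowly for a second allylation.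

Step 7
Reactants: 12 (1S,4S,5S,7S)-7-chloro-1-methyl-7-(2-methylprop-2-en-1-yl)-4-(propan-2-yl)-4-[(triethylsilyl)oxy]bicyclo[3.2.0]heptan-6-one
Product: 13 1-[(1S,4S,5S,7S)-7-chloro-1-methyl-6-oxo-4-(propan-2-yl)-4-[(triethylsilyl)oxy]bicyclo[3.2.0]heptan-7-yl]-3-iodo-2-methylpropan-2-yl acetate (both C8 epimers)
Conditions: N-iodosuccinimide, AcOH (10 equiv), CH2Cl2, 0 °C → rt, dark
Reagents that add atoms: N-iodosuccinimide, O=C1CCC(=O)N1I; acetic acid, CC(O)=O
Why: Markovnikov iodoacetoxylation (iodonium ion opened by acetate at the tertiary carbon) converts the 1,1-disubstituted alkene into the primary C7 iodide and a tertiary C8 acetate, and the uncontrolled C8 centre is harmless because it becomes sp2 in step 9.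

Step 8
Reactants: 13 1-[(1S,4S,5S,7S)-7-chloro-1-methyl-6-oxo-4-(propan-2-yl)-4-[(triethylsilyl)oxy]bicyclo[3.2.0]heptan-7-yl]-3-iodo-2-methylpropan-2-yl acetate
Product: 14 cis-fused 8-acetoxy-10-chloro-4β-isopropyl-1β,8-dimethyl-4α-(triethylsilyloxy)perhydroazulen-6-one (route numbering; 5β-H; C8/C10 epimers)
Conditions: Bu3SnH (1.2 equiv) and AIBN (0.2 equiv) added over 8 h by syringe pump, benzene (0.005 M), 80 °C
Reagents that add atoms: none
Why: Bu3Sn• removes the iodine atom (orders of magnitude faster than it attacks the tertiary α-chloro ketone), and the primary C7 radical adds 5-exo-trig to the strained carbonyl carbon C6 from the exo face on which the chain sits, forming C6–C7 and a bicyclo[3.2.0]heptan-1-oxyl radical. β-Scission of the shared C6–C10 bond opens the four-membered ring to the cycloheptanone and leaves a chlorine-stabilised secondary radical at C10 that takes hydrogen from Bu3SnH; this is a Dowd–Beckwith three-carbon ring expansion, closest to the known expansion of fused α-(3-halopropyl)cyclobutanones to cis-fused cycloheptanones. The seven-membered ring thus arises by a five-membered exo closure onto C=O followed by fragmentation, not by a direct seven-ring closure, and C1, C4 and C5 are carried through unchanged (cis fusion retained). The one new stereocentre, C10 (CHCl), forms without control by hydrogen transfer to either face and is erased together with C8 in step 9. Cyclisation has to outrun reduction of the C7 radical, which slow stannane addition at high dilution, the quaternary C8 (gem-disubstituent effect) and the exo chain should secure; the 1,2-acetoxy shift of the β-acetoxy radical is far slower. Fragmentation has to follow C6–C10 and not C5–C6, which the radical-stabilising chlorine on C10 favours.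

Step 9
Reactants: 14 cis-fused 8-acetoxy-10-chloro-4β-isopropyl-1β,8-dimethyl-4α-(triethylsilyloxy)perhydroazulen-6-one
Product: 16 cis-fused 4β-isopropyl-1β,8-dimethyl-4α-(triethylsilyloxy)hydroazula-7,9-dien-6-one (5β-H), via chloro enone 15 (not isolated)
Conditions: DBU (4 equiv), toluene, rt → 80 °C
Reagents that add atoms: none
Why: Two consecutive E1cB eliminations, the β-acetoxy ketone first giving the C7=C8 enone and its dienolate then expelling chloride from C10 (vinylogous dehydrochlorination), deliver the linear dienone and remove the C8 and C10 stereocentres.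

Step 10
Reactants: 16 cis-fused 4β-isopropyl-1β,8-dimethyl-4α-(triethylsilyloxy)hydroazula-7,9-dien-6-one
Product: 18 trans-fused 4β-isopropyl-1β,8-dimethyl-4α-(triethylsilyloxy)hydroazula-7,9-dien-6-one (5α-H), via lithium enolate 17 (not isolated)
Conditions: LiN(iPr)2 (1.3 equiv), THF, −78 → −40 °C; then cannulated into AcOH/THF, −78 °C
Reagents that add atoms: none
Why: Epimerisation through enolate formation and kinetic protonation: H-5 is the only α-hydrogen of the dienone, and the proton should return to C5 of the cross-conjugated enolate from the α-face because the β-face is flanked by the C1 methyl and the C4 isopropyl group, giving the trans ring fusion.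

Step 11
Reactants: 18 trans-fused 4β-isopropyl-1β,8-dimethyl-4α-(triethylsilyloxy)hydroazula-7,9-dien-6-one
Product: 19 trans-fused 9α,10α-epoxy-4β-isopropyl-1β,8-dimethyl-4α-(triethylsilyloxy)hydroazul-7-en-6-one
Conditions: mCPBA, NaHCO3, CH2Cl2, 0 °C
Reagents that add atoms: 3-chloroperoxybenzoic acid, OOC(=O)c1cccc(Cl)c1
Why: Prilezhaev epoxidation of the more electron-rich γ,δ-double bond of the dienone from the α-face, anti to the axial C1 methyl of the trans-fused ring system, sets the C10–O bond in the required configuration.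

Step 12
Reactants: 19 trans-fused 9α,10α-epoxy-4β-isopropyl-1β,8-dimethyl-4α-(triethylsilyloxy)hydroazul-7-en-6-one
Product: 21 4β-isopropyl-1β,8-dimethyl-4α-(triethylsilyloxy)hydroazul-8-ene-6α,10α-diol (5α-H), via hydroxy enone 20 (not isolated)
Conditions: SmI2 (2.5 equiv), THF/MeOH, −78 °C; then SmI2 (2.5 equiv), H2O, Et3N, −78 → 0 °C
Reagents that add atoms: none
Why: SmI2 reduction of a vinylogous epoxy ketone (electron transfer, cleavage of the allylic C9–O bond, kinetic protonation of the samarium dienolate at C7) gives the 10α-hydroxy Δ8-ketone with C10 unchanged, and the SmI2–water–amine ketone reduction that follows should give the more stable equatorial 6α-alcohol (H-6 anti to H-5), as electron-transfer reductions of ring ketones generally do.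

Step 13
Reactants: 21 4β-isopropyl-1β,8-dimethyl-4α-(triethylsilyloxy)hydroazul-8-ene-6α,10α-diol; 22 tigloyl chloride [(E)-2-methylbut-2-enoyl chloride]
Product: 23 6α-hydroxy-4β-isopropyl-1β,8-dimethyl-4α-(triethylsilyloxy)hydroazul-8-en-10α-yl (E)-2-methylbut-2-enoate
Conditions: pyridine, DMAP (cat.), CH2Cl2, 0 °C
Reagents that add atoms: none
Why: DMAP-catalysed acylation should take place at the allylic C10 hydroxyl because the C6 hydroxyl is shielded by the syn silyloxy group on the neighbouring C4.

Step 14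
Reactants: 23 6α-hydroxy-4β-isopropyl-1β,8-dimethyl-4α-(triethylsilyloxy)hydroazul-8-en-10α-yl (E)-2-methylbut-2-enoate
Product: 24 4α,6α-dihydroxy-4β-isopropyl-1β,8-dimethylhydroazul-8-en-10α-yl (E)-2-methylbut-2-enoate
Conditions: HF·pyridine, pyridine/THF, 0 °C → rt
Reagents that add atoms: none
Why: Fluoride-mediated cleavage of the tertiary silyl ether under buffered, non-basic conditions leaves the allylic ester intact and uncovers the C6 hydroxyl for acylation.

Step 15
Reactants: 24 4α,6α-dihydroxy-4β-isopropyl-1β,8-dimethylhydroazul-8-en-10α-yl (E)-2-methylbut-2-enoate; 25 4-acetoxybenzoic acid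
Product: 27 4α-hydroxy-4β-isopropyl-1β,8-dimethyl-10α-[(E)-2-methylbut-2-enoyloxy]hydroazul-8-en-6α-yl 4-acetoxybenzoate, via mixed anhydride 26 (not isolated)
Conditions: 25, 2,4,6-trichlorobenzoyl chloride, Et3N, THF, rt; then 24, DMAP, toluene, 40 °C
Reagents that add atoms: none
Why: Yamaguchi esterification transfers the aroyl group through the acylpyridinium ion to the secondary C6 hydroxyl, the tertiary C4 hydroxyl being too hindered to react.

Step 16
Reactants: 27 4α-hydroxy-4β-isopropyl-1β,8-dimethyl-10α-[(E)-2-methylbut-2-enoyloxy]hydroazul-8-en-6α-yl 4-acetoxybenzoate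
Product: 28 (3S,3aS,4S,8R,8aS)-3-hydroxy-6,8a-dimethyl-8-{[(2E)-2-methylbut-2-enoyl]oxy}-3-(propan-2-yl)-1,2,3,3a,4,5,8,8a-octahydroazulen-4-yl 4-hydroxybenzoate (target)
Conditions: K2CO3 (0.2 equiv), MeOH, 0 °C
Reagents that add atoms: none
Why: Base-catalysed methanolysis (transesterification) of the activated aryl acetate is much faster than attack on the two hindered alkyl esters and frees the phenol.

**Compound list**

1 | (R)-(−)-terpinen-4-ol | CC1=CC[C@@](O)(C(C)C)CC1 | starting material
2 | (R)-triethyl{[4-methyl-1-(propan-2-yl)cyclohex-3-en-1-yl]oxy}silane | CC1=CC[C@@](O[Si](CC)(CC)CC)(C(C)C)CC1 | intermediate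
3 | ozonide of 2 (1,2,4-trioxolane across the former C=C) | CC12CC[C@](O[Si](CC)(CC)CC)(C(C)C)CC(OO1)O2 | intermediate
4 | (R)-6-oxo-3-(propan-2-yl)-3-[(triethylsilyl)oxy]heptanal | O=CC[C@@](O[Si](CC)(CC)CC)(C(C)C)CCC(C)=O | intermediate
5 | aldol adduct, (5S)-2-hydroxy-2-methyl-5-(propan-2-yl)-5-[(triethylsilyl)oxy]cyclopentane-1-carbaldehyde (C1, C2 undefined) | O=CC1C(C)(O)CC[C@]1(O[Si](CC)(CC)CC)C(C)C | intermediate
6 | (S)-2-methyl-5-(propan-2-yl)-5-[(triethylsilyl)oxy]cyclopent-1-ene-1-carbaldehyde | O=CC1=C(C)CC[C@]1(O[Si](CC)(CC)CC)C(C)C | intermediate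
7 | (S)-triethyl{[3-methyl-1-(propan-2-yl)cyclopent-2-en-1-yl]oxy}silane | CC1=C[C@@](O[Si](CC)(CC)CC)(C(C)C)CC1 | intermediate
8 | trichloroacetyl chloride | ClC(Cl)(Cl)C(Cl)=O | starting material
9 | dichloroketene | ClC(Cl)=C=O | intermediate
10 | (1S,4S,5S)-7,7-dichloro-1-methyl-4-(propan-2-yl)-4-[(triethylsilyl)oxy]bicyclo[3.2.0]heptan-6-one | O=C1C(Cl)(Cl)[C@@]2(C)CC[C@](O[Si](CC)(CC)CC)(C(C)C)[C@@H]12 | intermediate
11 | tributyl(2-methylprop-2-en-1-yl)stannane | CCCC[Sn](CCCC)(CCCC)CC(C)=C | starting material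
12 | (1S,4S,5S,7S)-7-chloro-1-methyl-7-(2-methylprop-2-en-1-yl)-4-(propan-2-yl)-4-[(triethylsilyl)oxy]bicyclo[3.2.0]heptan-6-one | O=C1[C@](Cl)(CC(C)=C)[C@@]2(C)CC[C@](O[Si](CC)(CC)CC)(C(C)C)[C@@H]12 | intermediate
13 | 1-[(1S,4S,5S,7S)-7-chloro-1-methyl-6-oxo-4-(propan-2-yl)-4-[(triethylsilyl)oxy]bicyclo[3.2.0]heptan-7-yl]-3-iodo-2-methylpropan-2-yl acetate (C8 epimers; key-step precursor) | O=C1[C@](Cl)(CC(C)(OC(C)=O)CI)[C@@]2(C)CC[C@](O[Si](CC)(CC)CC)(C(C)C)[C@@H]12 | intermediate
14 | cis-fused 8-acetoxy-10-chloro-4β-isopropyl-1β,8-dimethyl-4α-(triethylsilyloxy)perhydroazulen-6-one (5β-H; C8/C10 epimers; key-step product) | O=C1CC(C)(OC(C)=O)CC(Cl)[C@@]2(C)CC[C@](O[Si](CC)(CC)CC)(C(C)C)[C@@H]12 | intermediate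
15 | cis-fused 10-chloro-4β-isopropyl-1β,8-dimethyl-4α-(triethylsilyloxy)hydroazul-7-en-6-one (C10 epimers) | O=C1C=C(C)CC(Cl)[C@@]2(C)CC[C@](O[Si](CC)(CC)CC)(C(C)C)[C@@H]12 | intermediate
16 | cis-fused (5β-H) 4β-isopropyl-1β,8-dimethyl-4α-(triethylsilyloxy)hydroazula-7,9-dien-6-one | C1=CC(C)=CC(=O)[C@H]2[C@]1(C)CC[C@]2(O[Si](CC)(CC)CC)C(C)C | intermediate
17 | lithium C5=C6 enolate of the dienone | [Li+].[O-]C1=C2[C@@](O[Si](CC)(CC)CC)(C(C)C)CC[C@]2(C)C=CC(C)=C1 | intermediate
18 | trans-fused (5α-H) 4β-isopropyl-1β,8-dimethyl-4α-(triethylsilyloxy)hydroazula-7,9-dien-6-one | C1=CC(C)=CC(=O)[C@@H]2[C@]1(C)CC[C@]2(O[Si](CC)(CC)CC)C(C)C | intermediate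
19 | trans-fused 9α,10α-epoxy-4β-isopropyl-1β,8-dimethyl-4α-(triethylsilyloxy)hydroazul-7-en-6-one | O3[C@@H]1[C@H]3C(C)=CC(=O)[C@@H]2[C@]1(C)CC[C@]2(O[Si](CC)(CC)CC)C(C)C | intermediate
20 | trans-fused 10α-hydroxy-4β-isopropyl-1β,8-dimethyl-4α-(triethylsilyloxy)hydroazul-8-en-6-one | O[C@@H]1C=C(C)CC(=O)[C@@H]2[C@]1(C)CC[C@]2(O[Si](CC)(CC)CC)C(C)C | intermediate
21 | 4β-isopropyl-1β,8-dimethyl-4α-(triethylsilyloxy)hydroazul-8-ene-6α,10α-diol (5α-H) | O[C@@H]1C=C(C)C[C@H](O)[C@@H]2[C@]1(C)CC[C@]2(O[Si](CC)(CC)CC)C(C)C | intermediate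
22 | tigloyl chloride, (E)-2-methylbut-2-enoyl chloride | C/C=C(\C)C(Cl)=O | starting material
23 | 6α-hydroxy-4β-isopropyl-1β,8-dimethyl-4α-(triethylsilyloxy)hydroazul-8-en-10α-yl (E)-2-methylbut-2-enoate | C/C=C(\C)C(=O)O[C@@H]1C=C(C)C[C@H](O)[C@@H]2[C@]1(C)CC[C@]2(O[Si](CC)(CC)CC)C(C)C | intermediate
24 | 4α,6α-dihydroxy-4β-isopropyl-1β,8-dimethylhydroazul-8-en-10α-yl (E)-2-methylbut-2-enoate | C/C=C(\C)C(=O)O[C@@H]1C=C(C)C[C@H](O)[C@@H]2[C@]1(C)CC[C@]2(O)C(C)C | intermediate
25 | 4-acetoxybenzoic acid | CC(=O)Oc1ccc(cc1)C(O)=O | starting material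
26 | 4-acetoxybenzoic 2,4,6-trichlorobenzoic anhydride | CC(=O)Oc1ccc(cc1)C(=O)OC(=O)c1c(Cl)cc(Cl)cc1Cl | intermediate
27 | 4α-hydroxy-4β-isopropyl-1β,8-dimethyl-10α-[(E)-2-methylbut-2-enoyloxy]hydroazul-8-en-6α-yl 4-acetoxybenzoate | C/C=C(\C)C(=O)O[C@@H]1C=C(C)C[C@H](OC(=O)c2ccc(OC(C)=O)cc2)[C@@H]2[C@]1(C)CC[C@]2(O)C(C)C | intermediate
28 | (3S,3aS,4S,8R,8aS)-3-hydroxy-6,8a-dimethyl-8-{[(2E)-2-methylbut-2-enoyl]oxy}-3-(propan-2-yl)-1,2,3,3a,4,5,8,8a-octahydroazulen-4-yl 4-hydroxybenzoate | C/C=C(\C)C(=O)O[C@@H]1C=C(C)C[C@H](OC(=O)c2ccc(O)cc2)[C@@H]2[C@]1(C)CC[C@]2(O)C(C)C | target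

**Step count**

Total: 16 steps. Longest linear sequence: 16 steps (1 → 28); 8, 11, 22 and 25 are purchased.

**Steps most likely to fail**

Step 10 (inversion of C5). The amide base may fail to reach H-5, which sits on the β-face between the C1 methyl and the C4 isopropyl group, and remove a γ-hydrogen of the C8 methyl instead; the quench would then return cis ketone or a deconjugated isomer. The fallback reaches the C5 enolate without an amide deprotonation. It sets out from 16: Mn(OAc)3 in benzene at reflux (α′-acetoxylation of the enone through its manganese enolate) gives the 5-acetoxy dienone F1. SmI2 in THF/MeOH at −78 °C (reductive cleavage of an α-acyloxy ketone) then forms the samarium enolate F2 regiospecifically at C5=C6, and methanol protonates it in situ from the open α-face. The route is rejoined at 18.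

Step 12 (C6 configuration). Hydrogen delivery to C6 from the α-face would give the axial 6β-alcohol, and the β,γ-enone may also slip into conjugation before it is reduced. The fallback separates the two events and sets C6 by kinetic reduction and inversion. It sets out from 19: the SmI2/MeOH stage alone is run at −78 °C and the hydroxy enone 20 is isolated. Acylation with 22 (pyridine, DMAP, CH2Cl2, 0 °C) gives the 10-O-tigloyl ketone F3. NaBH4 in MeOH at −20 °C, attacking anti to the angular methyl, gives the axial 6β-alcohol F4, and HF·pyridine then frees the tertiary hydroxyl to give the 4α,6β-diol F5. A Mitsunobu esterification with 25 (PPh3, DIAD, toluene) installs the aroyl group with inversion at C6 and rejoins the route at 27.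

Step 13 (site selectivity). Acylation may not discriminate between O10 and O6, or may drift to O6. The fallback masks the C4/C6 syn-diol instead of relying on shielding. It sets out from 21: HF·pyridine gives the 4α,6α,10α-triol F6, and PhB(OH)2 (toluene, 4 Å MS) ties O4 and O6 into the six-membered cyclic phenylboronate F7. The one remaining hydroxyl is acylated with 22 (pyridine, DMAP) to give the boronate tiglate F8, and boronate exchange with pinacol releases the diol. The route is rejoined at 24.

**Further compounds**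

F1 | step 10 | 5-acetoxy-4β-isopropyl-1β,8-dimethyl-4α-(triethylsilyloxy)hydroazula-7,9-dien-6-one (C5 undefined) | C1=CC(C)=CC(=O)C2(OC(C)=O)[C@]1(C)CC[C@]2(O[Si](CC)(CC)CC)C(C)C
F2 | step 10 | diiodosamarium C5=C6 enolate of the dienone (trivalent samarium) | [Sm+3].[I-].[I-].[O-]C1=C2[C@@](O[Si](CC)(CC)CC)(C(C)C)CC[C@]2(C)C=CC(C)=C1
F3 | step 12 | trans-fused 4β-isopropyl-1β,8-dimethyl-6-oxo-4α-(triethylsilyloxy)hydroazul-8-en-10α-yl (E)-2-methylbut-2-enoate | C/C=C(\C)C(=O)O[C@@H]1C=C(C)CC(=O)[C@@H]2[C@]1(C)CC[C@]2(O[Si](CC)(CC)CC)C(C)C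
F4 | step 12 | 6β-hydroxy-4β-isopropyl-1β,8-dimethyl-4α-(triethylsilyloxy)hydroazul-8-en-10α-yl (E)-2-methylbut-2-enoate | C/C=C(\C)C(=O)O[C@@H]1C=C(C)C[C@@H](O)[C@@H]2[C@]1(C)CC[C@]2(O[Si](CC)(CC)CC)C(C)C
F5 | step 12 | 4α,6β-dihydroxy-4β-isopropyl-1β,8-dimethylhydroazul-8-en-10α-yl (E)-2-methylbut-2-enoate | C/C=C(\C)C(=O)O[C@@H]1C=C(C)C[C@@H](O)[C@@H]2[C@]1(C)CC[C@]2(O)C(C)C
F6 | step 13 | 4β-isopropyl-1β,8-dimethylhydroazul-8-ene-4α,6α,10α-triol (5α-H) | O[C@@H]1C=C(C)C[C@H](O)[C@@H]2[C@]1(C)CC[C@]2(O)C(C)C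
F7 | step 13 | cyclic phenylboronate of F6 across O4 and O6 (10α-OH free) | O[C@@H]1C=C(C)C[C@H](OB3c4ccccc4)[C@@H]2[C@]1(C)CC[C@]2(O3)C(C)C
F8 | step 13 | 10α-tiglate of the O4,O6-phenylboronate | C/C=C(\C)C(=O)O[C@@H]1C=C(C)C[C@H](OB3c4ccccc4)[C@@H]2[C@]1(C)CC[C@]2(O3)C(C)C
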